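The oxolane ring (O, C1–C4; numbering in the remark) has an unsubstituted C2–C3 ethano unit, and its C4 methyl (C15) is cis to C10. Both features are read as a 7-oxanorbornene: a 2,4-disubstituted furan supplies C1, C4, C10 and C15, and an acrylimide serves as ethylene equivalent. One catalytic asymmetric Diels–Alder reaction forms C1–C2 and C3–C4 and sets both oxolane stereocentres; ozonolysis of the etheno bridge, deoxygenation at C15 and decarboxylation then give a methyl ketone. Aldol union with a furan aldehyde, chelation-controlled methylation, furan-to-butenolide oxidation and a ring-closing vinylogous aldol condensation complete the skeleton.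

Key step: step 4

Remark: sesquiterpene numbering is used (oxolane O–C1(H)–C2H2–C3H2–C4(CH3 = C15); C5H=C6 enol-ether carbon; C7; C8 angeloyloxy; C9H2; C10(OH)(CH3 = C14); C11(CH2OAc = C13); C12 lactone C=O), and the structure is taken exactly as written, (1S,4S,8S,10R), which places C5 and C10 trans across the oxolane ring (C10 cis to C15).

Step 1
Reactants: 1 4-bromofuran-2-carbaldehyde
Product: 2 4-methylfuran-2-carbaldehyde
Conditions: MeB(OH)2, Pd(dppf)Cl2 (5 mol %), K2CO3, 1,4-dioxane/H2O, 90 °C
Reagents that add atoms: methylboronic acid, CB(O)O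
Why: Suzuki–Miyaura coupling (oxidative addition of zerovalent palladium into the C–Br bond, transmetalation, reductive elimination) installs the methyl group that later becomes C9, and the aldehyde is inert under these conditions.

Step 2
Reactants: 2 4-methylfuran-2-carbaldehyde
Product: 3 (4-methylfuran-2-yl)methanol
Conditions: NaBH4, MeOH, 0 °C
Reagents that add atoms: none
Why: Borohydride reduction of the aldehyde should give the primary alcohol (the future C5 oxygen) without touching the furan.

Step 3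
Reactants: 3 (4-methylfuran-2-yl)methanol
Product: 4 tert-butyl(dimethyl)[(4-methylfuran-2-yl)methoxy]silane
Conditions: TBSCl, imidazole, DMF, rt
Reagents that add atoms: tert-butyl(chloro)dimethylsilane, CC(C)(C)[Si](C)(C)Cl
Why: Imidazole-mediated silylation gives a primary silyl ether that should tolerate the Lewis acid, ozone, radical, base and organometallic steps ahead and is the most labile silyl group when it is removed in step 16.

Step 4
Reactants: 4 tert-butyl(dimethyl)[(4-methylfuran-2-yl)methoxy]silane; 5 3-(prop-2-enoyl)-1,3-oxazolidin-2-one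
Product: 6 endo adduct 3-{[(1S,2S,4S)-1-({[tert-butyl(dimethyl)silyl]oxy}methyl)-5-methyl-7-oxabicyclo[2.2.1]hept-5-en-2-yl]carbonyl}-1,3-oxazolidin-2-one
Conditions: [Cu(tBu-box)](SbF6)2 (10 mol %; tBu-box = 2,2′-(propane-2,2-diyl)bis[(4S)-4-tert-butyl-4,5-dihydro-1,3-oxazole]), 5 (1.5 equiv), CH2Cl2, −78 °C; minor isomers removed by chromatography
Reagents that add atoms: none
Why: Bidentate binding of imide 5 to the divalent copper complex lowers its LUMO and fixes the s-cis enoyl unit in a square-planar chelate, so that furan 4 adds in a concerted, asynchronous [4π+2π] cycloaddition in which the unsubstituted furan C5 (target C1) bonds to the β-carbon (target C2) and the substituted furan C2 (target C4) to the α-carbon (target C3); the closest known reaction is the copper–bis(oxazoline)-catalysed Diels–Alder reaction of furan itself with this imide. The step closes the six-membered carbocycle of the oxanorbornene, and with it the oxolane ring O–C1–C2–C3–C4, by suprafacial–suprafacial cycloaddition in which both σ-bonds form in one event. The two bridgehead stereocentres (target C1 and the quaternary C4) are set together because only one furan face reacts: the tert-butyl group of the (S,S)-ligand shields the α-Si face of the dienophile, the diene adds to the α-Re face, and the endo transition state then fixes which furan face is used; the acyl-bearing centre (target C3) follows the same endo preference and is erased in step 8. The step needs "ortho" regioselectivity (acyl carbon next to the substituted bridgehead) and endo selectivity, because the regio- or exo-isomers would lead to the antipodal oxolane after decarboxylation; the largest HOMO coefficient at the unsubstituted furan C5, reinforced by both the 2-alkyl and the 4-methyl group, secures the former, kinetic control at −78 °C the latter, and the minor isomers are separable at this stage. The etheno bridge holds the future C15 and C10 cis, which is the trans relationship of C5 and C10 in the target.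

Step 5
Reactants: 6 endo adduct
Product: 7 3-{[(2S,3S,5S)-5-acetyl-2-({[tert-butyl(dimethyl)silyl]oxy}methyl)-2-formyloxolan-3-yl]carbonyl}-1,3-oxazolidin-2-one
Conditions: O3, CH2Cl2/MeOH, −78 °C; then Me2S, −78 °C → rt
Reagents that add atoms: ozone, [O-][O+]=O
Why: Ozonolysis of the only C=C bond (strained, trisubstituted) releases the acetyl group on C1 (its methyl is C9) and the formyl group (C15) on C4 without touching either oxolane stereocentre.

Step 6
Reactants: 7 keto aldehyde imide
Product: 9 3-{[(2S,3S,5S)-5-acetyl-2-({[tert-butyl(dimethyl)silyl]oxy}methyl)-2-methyloxolan-3-yl]carbonyl}-1,3-oxazolidin-2-one, via tosylhydrazone 8 (not isolated)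
Conditions: TsNHNH2 (1.05 equiv), THF/MeOH, 0 °C → rt; then catecholborane, CHCl3, 0 °C; then NaOAc·3H2O, 60 °C
Reagents that add atoms: none
Why: The aldehyde should condense with one equivalent of the sulfonylhydrazide in preference to the methyl ketone, and hydroboration of the C=N bond followed by acetate-induced loss of sulfinate and dinitrogen (tosylhydrazone reduction, a mild Wolff–Kishner-type deoxygenation) turns C15 into the methyl group without an alcohol intermediate that could lactonise onto the cis imide.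

Step 7
Reactants: 9 imide
Product: 10 (2S,3S,5S)-5-acetyl-2-({[tert-butyl(dimethyl)silyl]oxy}methyl)-2-methyloxolane-3-carboxylic acid
Conditions: LiOH, H2O2, THF/H2O, 0 °C; Na2SO3; then 1 M HCl to pH 3
Reagents that add atoms: lithium hydroperoxide (from LiOH and H2O2), [Li+].[O-]O
Why: Hydroperoxide cleavage of the N-acyloxazolidinone attacks the exocyclic carbonyl selectively and is only weakly basic, which should limit epimerisation at the α-alkoxy ketone centre C1.

Step 8
Reactants: 10 carboxylic acid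
Product: 12 1-[(2S,5S)-5-({[tert-butyl(dimethyl)silyl]oxy}methyl)-5-methyloxolan-2-yl]ethan-1-one, via thiohydroxamate ester 11 (not isolated)
Conditions: 1-hydroxypyridine-2(1H)-thione, DCC, DMAP (cat.), CH2Cl2, 0 °C → rt, dark; then Bu3SnH, AIBN (cat.), benzene, 80 °C
Reagents that add atoms: none
Why: Barton decarboxylation converts the acid into the C3 radical, which is reduced to CH2 in a tin hydride chain (erasing the C3 stereocentre), so that the acrylimide has served as a traceless ethylene equivalent; tin hydride, unlike a thiol, should not abstract the activated C1–H.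

Step 9
Reactants: 13 furan-3,4-diyldimethanol
Product: 14 [4-(hydroxymethyl)furan-3-yl]methyl acetate
Conditions: immobilised Candida antarctica lipase B (a hydrolase), vinyl acetate, THF, rt
Reagents that add atoms: vinyl acetate, C=COC(C)=O
Why: Lipase-catalysed transesterification acylates one of the two equivalent primary alcohols and slows at the monoacetate, which avoids the statistical mixture of a chemical acetylation.

Step 10
Reactants: 14 monoacetate
Product: 15 (4-formylfuran-3-yl)methyl acetate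
Conditions: MnO2, CH2Cl2, rt
Reagents that add atoms: none
Why: MnO2 oxidises the heteroaryl carbinol to the non-enolisable aldehyde without over-oxidation.

Step 11
Reactants: 12 methyl ketone; 15 (4-formylfuran-3-yl)methyl acetate
Product: 17 {4-[(1S)-3-[(2S,5S)-5-({[tert-butyl(dimethyl)silyl]oxy}methyl)-5-methyloxolan-2-yl]-1-hydroxy-3-oxopropyl]furan-3-yl}methyl acetate, via boron enolate 16 (not isolated)
Conditions: (+)-Ipc2BCl, Et3N, Et2O, −78 → −40 °C; then 15, −78 → −20 °C; H2O2, MeOH, pH 7 buffer, 0 °C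
Reagents that add atoms: none
Why: Kinetic enolisation at the methyl group (not at C1) and a boron-mediated aldol addition under reagent control of the isopinocampheyl ligands, whose methyl-ketone enolates add to the Si face of the aldehyde, should set C8 as S; any C8 epimer is a separable diastereomer.

Step 12
Reactants: 17 aldol adduct
Product: 18 triisopropylsilyl ether of 17 at the C8 hydroxyl
Conditions: TIPSOTf, 2,6-lutidine, CH2Cl2, −78 → 0 °C
Reagents that add atoms: triisopropylsilyl trifluoromethanesulfonate, CC(C)[Si](OS(=O)(=O)C(F)(F)F)(C(C)C)C(C)C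
Why: Silylation with the silyl triflate blocks the β-oxygen as a bulky, non-chelating ether that should last until step 19.

Step 13
Reactants: 18 silyl ether ketone
Product: 19 {4-[(1S,3R)-3-[(2S,5S)-5-({[tert-butyl(dimethyl)silyl]oxy}methyl)-5-methyloxolan-2-yl]-3-hydroxy-1-{[tri(propan-2-yl)silyl]oxy}butyl]furan-3-yl}methanol
Conditions: MeMgBr (5 equiv), CH2Cl2/Et2O, −78 → 0 °C; then H2O
Reagents that add atoms: methylmagnesium bromide, C[Mg]Br
Why: In this chelation-controlled Grignard addition magnesium bridges the ketone oxygen and the oxolane oxygen, the methyl group is delivered to the carbonyl face opposite the ring CH2 (C2) to give the 10R tertiary alcohol, and the excess reagent cleaves the acetate to the alcohol needed in step 14.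

Step 14
Reactants: 19 furan diol
Product: 21 4-[(1S,3R)-3-[(2S,5S)-5-({[tert-butyl(dimethyl)silyl]oxy}methyl)-5-methyloxolan-2-yl]-3-hydroxy-1-{[tri(propan-2-yl)silyl]oxy}butyl]-3-(hydroxymethyl)furan-2(5H)-one, via furylboronate 20 (not isolated)
Conditions: n-BuLi (3.3 equiv), THF, −78 → 0 °C; B(OMe)3, −78 °C → rt; then H2O2, NaHCO3, 0 °C; Et3N (cat.), rt
Reagents that add atoms: hydrogen peroxide, OO
Why: Alkoxide-directed ortho-lithiation should place lithium at the furan α-carbon next to the CH2O− group (C12), and borylation followed by peroxide oxidation of the C–B bond gives the 2-hydroxyfuran, which tautomerises to the conjugated butenolide with the carbonyl at C12 and a CH2 group at C6.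

Step 15
Reactants: 21 butenolide diol
Product: 22 tert-butyldiphenylsilyl ether of 21 at the primary C13 hydroxyl
Conditions: TBDPSCl, imidazole, CH2Cl2, 0 °C
Reagents that add atoms: tert-butyl(chloro)diphenylsilane, CC(C)(C)[Si](Cl)(c1ccccc1)c1ccccc1
Why: Silylation is selective for the primary alcohol over the tertiary one and uses a silyl group that outlasts the removal of the primary TBS ether.

Step 16
Reactants: 22 tris-silyl ether
Product: 23 primary alcohol at C5 (TBS group removed)
Conditions: HF·pyridine, pyridine, THF, 0 °C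
Reagents that add atoms: none
Why: Buffered fluoride desilylation should remove the least robust silyl ether (primary TBS) in preference to the secondary TIPS and the primary TBDPS ethers.

Step 17
Reactants: 23 primary alcohol
Product: 24 (2S,5S)-5-[(2R,4S)-4-[4-({[tert-butyl(diphenyl)silyl]oxy}methyl)-5-oxo-2,5-dihydrofuran-3-yl]-2-hydroxy-4-{[tri(propan-2-yl)silyl]oxy}butan-2-yl]-2-methyloxolane-2-carbaldehyde
Conditions: Dess–Martin periodinane, CH2Cl2, rt
Reagents that add atoms: none
Why: Dess–Martin oxidation converts the neopentyl primary alcohol into the non-enolisable aldehyde and leaves the tertiary alcohol and the butenolide untouched.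

Step 18
Reactants: 24 aldehyde butenolide
Product: 27 (1S,2E,8S,10R,11S)-6-({[tert-butyl(diphenyl)silyl]oxy}methyl)-1,10-dimethyl-10-[(triethylsilyl)oxy]-8-{[tri(propan-2-yl)silyl]oxy}-4,14-dioxatricyclo[9.2.1.0(3,7)]tetradeca-2,6-dien-5-one, via silyloxyfuran 25 (not isolated), via silyl aldol ether 26 (not isolated)
Conditions: TESOTf (4 equiv), Et3N (6 equiv), CH2Cl2 (0.002 M, slow addition of 24), −78 °C → rt; then DBU, rt
Reagents that add atoms: triethylsilyl trifluoromethanesulfonate, CC[Si](CC)(CC)OS(=O)(=O)C(F)(F)F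
Why: Intramolecular vinylogous Mukaiyama aldol addition of the 2-silyloxyfuran formed in situ (γ-carbon C6) to the silyl-triflate-activated C5 aldehyde at high dilution closes the ten-membered carbocycle, and DBU-induced E1cB loss of silanolate gives the ylidene butenolide with the C5=C6 geometry (C4 cis to C7) that the bridged ring is expected to accommodate, leaving no stereocentre at C5 or C6.

Step 19
Reactants: 27 silylated macrocycle
Product: 28 (1S,2E,8S,10R,11S)-8,10-dihydroxy-6-(hydroxymethyl)-1,10-dimethyl-4,14-dioxatricyclo[9.2.1.0(3,7)]tetradeca-2,6-dien-5-one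
Conditions: HF·pyridine (excess), THF, 0 °C → rt
Reagents that add atoms: none
Why: Excess HF·pyridine should cleave the three remaining silyl ethers under non-basic conditions that spare the ylidene butenolide.

Step 20
Reactants: 28 triol
Product: 29 [(1S,2E,8S,10R,11S)-8,10-dihydroxy-1,10-dimethyl-5-oxo-4,14-dioxatricyclo[9.2.1.0(3,7)]tetradeca-2,6-dien-6-yl]methyl acetate
Conditions: Ac2O (1.1 equiv), 2,4,6-collidine, CH2Cl2, −20 °C
Reagents that add atoms: acetic anhydride, CC(=O)OC(C)=O
Why: The unhindered primary allylic alcohol should be acetylated faster than the hindered ring secondary alcohol and the tertiary alcohol, and the low temperature and non-nucleophilic base avoid displacement at C13.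

Step 21
Reactants: 29 diol acetate; 30 angelic acid
Product: 32 CNP0162854.1, via mixed anhydride 31 (not isolated)
Conditions: 30, 2,4,6-trichlorobenzoyl chloride, Et3N, toluene, rt; then 29, 70 °C (no DMAP)
Reagents that add atoms: none
Why: Yamaguchi-type esterification through the mixed anhydride acylates the secondary C8 alcohol with retention at C8, and omitting DMAP should avoid isomerisation of the Z (angelate) double bond to the E (tiglate) isomer.

Compound list

1 | 4-bromofuran-2-carbaldehyde | O=Cc1cc(Br)co1 | starting material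
2 | 4-methylfuran-2-carbaldehyde | Cc1coc(C=O)c1 | intermediate
3 | (4-methylfuran-2-yl)methanol | Cc1coc(CO)c1 | intermediate
4 | tert-butyl(dimethyl)[(4-methylfuran-2-yl)methoxy]silane | Cc1coc(CO[Si](C)(C)C(C)(C)C)c1 | intermediate
5 | 3-(prop-2-enoyl)-1,3-oxazolidin-2-one | C=CC(=O)N1CCOC1=O | starting material
6 | 3-{[(1S,2S,4S)-1-({[tert-butyl(dimethyl)silyl]oxy}methyl)-5-methyl-7-oxabicyclo[2.2.1]hept-5-en-2-yl]carbonyl}-1,3-oxazolidin-2-one (endo acyl) | CC1=C[C@]2(CO[Si](C)(C)C(C)(C)C)O[C@H]1C[C@@H]2C(=O)N1CCOC1=O | intermediate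
7 | 3-{[(2S,3S,5S)-5-acetyl-2-({[tert-butyl(dimethyl)silyl]oxy}methyl)-2-formyloxolan-3-yl]carbonyl}-1,3-oxazolidin-2-one | CC(=O)[C@@H]1C[C@H](C(=O)N2CCOC2=O)[C@@](C=O)(CO[Si](C)(C)C(C)(C)C)O1 | intermediate
8 | (E)-4-methylbenzenesulfonylhydrazone of the formyl group of 7 | CC(=O)[C@@H]1C[C@H](C(=O)N2CCOC2=O)[C@@](/C=N/NS(=O)(=O)c2ccc(C)cc2)(CO[Si](C)(C)C(C)(C)C)O1 | intermediate (not isolated)
9 | 3-{[(2S,3S,5S)-5-acetyl-2-({[tert-butyl(dimethyl)silyl]oxy}methyl)-2-methyloxolan-3-yl]carbonyl}-1,3-oxazolidin-2-one | CC(=O)[C@@H]1C[C@H](C(=O)N2CCOC2=O)[C@@](C)(CO[Si](C)(C)C(C)(C)C)O1 | intermediate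
10 | (2S,3S,5S)-5-acetyl-2-({[tert-butyl(dimethyl)silyl]oxy}methyl)-2-methyloxolane-3-carboxylic acid | CC(=O)[C@@H]1C[C@H](C(=O)O)[C@@](C)(CO[Si](C)(C)C(C)(C)C)O1 | intermediate
11 | 2-thioxopyridin-1(2H)-yl ester of acid 10 | CC(=O)[C@@H]1C[C@H](C(=O)ON2C=CC=CC2=S)[C@@](C)(CO[Si](C)(C)C(C)(C)C)O1 | intermediate (not isolated)
12 | 1-[(2S,5S)-5-({[tert-butyl(dimethyl)silyl]oxy}methyl)-5-methyloxolan-2-yl]ethan-1-one | CC(=O)[C@@H]1CC[C@@](C)(CO[Si](C)(C)C(C)(C)C)O1 | intermediate
13 | furan-3,4-diyldimethanol | OCc1cocc1CO | starting material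
14 | [4-(hydroxymethyl)furan-3-yl]methyl acetate | CC(=O)OCc1cocc1CO | intermediate
15 | (4-formylfuran-3-yl)methyl acetate | CC(=O)OCc1cocc1C=O | intermediate
16 | bis(isopinocampheyl)boron enolate of 12 (O-boryl enol on the methyl side; ligands from (−)-α-pinene) | C=C(OB([C@H]1C[C@H]2C[C@@H]([C@@H]1C)C2(C)C)[C@H]1C[C@H]2C[C@@H]([C@@H]1C)C2(C)C)[C@@H]1CC[C@@](C)(CO[Si](C)(C)C(C)(C)C)O1 | intermediate (not isolated)
17 | {4-[(1S)-3-[(2S,5S)-5-({[tert-butyl(dimethyl)silyl]oxy}methyl)-5-methyloxolan-2-yl]-1-hydroxy-3-oxopropyl]furan-3-yl}methyl acetate | O[C@H](c1cocc1COC(C)=O)CC(=O)[C@@H]1CC[C@@](C)(CO[Si](C)(C)C(C)(C)C)O1 | intermediate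
18 | {4-[(1S)-3-[(2S,5S)-5-({[tert-butyl(dimethyl)silyl]oxy}methyl)-5-methyloxolan-2-yl]-3-oxo-1-{[tri(propan-2-yl)silyl]oxy}propyl]furan-3-yl}methyl acetate | CC(C)[Si](C(C)C)(C(C)C)O[C@H](c1cocc1COC(C)=O)CC(=O)[C@@H]1CC[C@@](C)(CO[Si](C)(C)C(C)(C)C)O1 | intermediate
19 | {4-[(1S,3R)-3-[(2S,5S)-5-({[tert-butyl(dimethyl)silyl]oxy}methyl)-5-methyloxolan-2-yl]-3-hydroxy-1-{[tri(propan-2-yl)silyl]oxy}butyl]furan-3-yl}methanol | CC(C)[Si](C(C)C)(C(C)C)O[C@H](c1cocc1CO)C[C@@](C)(O)[C@@H]1CC[C@@](C)(CO[Si](C)(C)C(C)(C)C)O1 | intermediate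
20 | dimethyl furan-2-ylboronate of 19 (boron at the α-carbon next to the CH2OH group; present as its lithium alkoxide) | CC(C)[Si](C(C)C)(C(C)C)O[C@H](c1coc(B(OC)OC)c1CO)C[C@@](C)(O)[C@@H]1CC[C@@](C)(CO[Si](C)(C)C(C)(C)C)O1 | intermediate (not isolated)
21 | 4-[(1S,3R)-3-[(2S,5S)-5-({[tert-butyl(dimethyl)silyl]oxy}methyl)-5-methyloxolan-2-yl]-3-hydroxy-1-{[tri(propan-2-yl)silyl]oxy}butyl]-3-(hydroxymethyl)furan-2(5H)-one | CC(C)[Si](C(C)C)(C(C)C)O[C@H](C1=C(CO)C(=O)OC1)C[C@@](C)(O)[C@@H]1CC[C@@](C)(CO[Si](C)(C)C(C)(C)C)O1 | intermediate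
22 | 3-({[tert-butyl(diphenyl)silyl]oxy}methyl) analogue of 21 | CC(C)[Si](C(C)C)(C(C)C)O[C@H](C1=C(CO[Si](c2ccccc2)(c2ccccc2)C(C)(C)C)C(=O)OC1)C[C@@](C)(O)[C@@H]1CC[C@@](C)(CO[Si](C)(C)C(C)(C)C)O1 | intermediate
23 | 3-({[tert-butyl(diphenyl)silyl]oxy}methyl)-4-[(1S,3R)-3-hydroxy-3-[(2S,5S)-5-(hydroxymethyl)-5-methyloxolan-2-yl]-1-{[tri(propan-2-yl)silyl]oxy}butyl]furan-2(5H)-one | CC(C)[Si](C(C)C)(C(C)C)O[C@H](C1=C(CO[Si](c2ccccc2)(c2ccccc2)C(C)(C)C)C(=O)OC1)C[C@@](C)(O)[C@@H]1CC[C@@](C)(CO)O1 | intermediate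
24 | (2S,5S)-5-[(2R,4S)-4-[4-({[tert-butyl(diphenyl)silyl]oxy}methyl)-5-oxo-2,5-dihydrofuran-3-yl]-2-hydroxy-4-{[tri(propan-2-yl)silyl]oxy}butan-2-yl]-2-methyloxolane-2-carbaldehyde | CC(C)[Si](C(C)C)(C(C)C)O[C@H](C1=C(CO[Si](c2ccccc2)(c2ccccc2)C(C)(C)C)C(=O)OC1)C[C@@](C)(O)[C@@H]1CC[C@@](C)(C=O)O1 | intermediate
25 | 2-(triethylsilyloxy)furan form of 24 with the C10 hydroxyl as triethylsilyl ether | CC(C)[Si](C(C)C)(C(C)C)O[C@H](c1coc(O[Si](CC)(CC)CC)c1CO[Si](c2ccccc2)(c2ccccc2)C(C)(C)C)C[C@@](C)(O[Si](CC)(CC)CC)[C@@H]1CC[C@@](C)(C=O)O1 | intermediate (not isolated)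
26 | (1S,8S,10R,11S)-6-({[tert-butyl(diphenyl)silyl]oxy}methyl)-1,10-dimethyl-2,10-bis[(triethylsilyl)oxy]-8-{[tri(propan-2-yl)silyl]oxy}-4,14-dioxatricyclo[9.2.1.0(3,7)]tetradec-6-en-5-one, mixture of epimers at C2 and C3 | CC(C)[Si](C(C)C)(C(C)C)O[C@H]1C[C@@](C)(O[Si](CC)(CC)CC)[C@@H]2CC[C@@](C)(C(O[Si](CC)(CC)CC)C3OC(=O)C(CO[Si](c4ccccc4)(c4ccccc4)C(C)(C)C)=C31)O2 | intermediate (not isolated)
27 | (1S,2E,8S,10R,11S)-6-({[tert-butyl(diphenyl)silyl]oxy}methyl)-1,10-dimethyl-10-[(triethylsilyl)oxy]-8-{[tri(propan-2-yl)silyl]oxy}-4,14-dioxatricyclo[9.2.1.0(3,7)]tetradeca-2,6-dien-5-one | CC(C)[Si](C(C)C)(C(C)C)O[C@H]1C[C@@](C)(O[Si](CC)(CC)CC)[C@@H]2CC[C@@](C)(/C=C3/OC(=O)C(CO[Si](c4ccccc4)(c4ccccc4)C(C)(C)C)=C31)O2 | intermediate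
28 | (1S,2E,8S,10R,11S)-8,10-dihydroxy-6-(hydroxymethyl)-1,10-dimethyl-4,14-dioxatricyclo[9.2.1.0(3,7)]tetradeca-2,6-dien-5-one | O[C@H]1C[C@@](C)(O)[C@@H]2CC[C@@](C)(/C=C3/OC(=O)C(CO)=C31)O2 | intermediate
29 | [(1S,2E,8S,10R,11S)-8,10-dihydroxy-1,10-dimethyl-5-oxo-4,14-dioxatricyclo[9.2.1.0(3,7)]tetradeca-2,6-dien-6-yl]methyl acetate | O[C@H]1C[C@@](C)(O)[C@@H]2CC[C@@](C)(/C=C3/OC(=O)C(COC(C)=O)=C31)O2 | intermediate
30 | angelic acid, (2Z)-2-methylbut-2-enoic acid | C/C=C(/C)C(O)=O | starting material
31 | (2Z)-2-methylbut-2-enoic 2,4,6-trichlorobenzoic anhydride | C/C=C(/C)C(=O)OC(=O)c1c(Cl)cc(Cl)cc1Cl | intermediate (not isolated)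
32 | CNP0162854.1, (1S,2E,8S,10R,11S)-6-[(acetyloxy)methyl]-10-hydroxy-1,10-dimethyl-5-oxo-4,14-dioxatricyclo[9.2.1.0(3,7)]tetradeca-2,6-dien-8-yl (2Z)-2-methylbut-2-enoate | C/C=C(/C)C(=O)O[C@H]1C[C@@](C)(O)[C@@H]2CC[C@@](C)(/C=C3/OC(=O)C(COC(C)=O)=C31)O2 | target

Total step count: 21 steps.
Longest linear sequence: 19 steps (1 → 32 through steps 1–8 and 11–21); the furan aldehyde 15 takes 2 further steps.

Steps most likely to fail

Step 4 (key Diels–Alder reaction). The cycloaddition may be slow at the hindered furan terminus, and exo or regioisomeric transition states, each of which leads to the antipodal oxolane once the acyl group is removed, may erode the enantiomeric purity. The fallback sets out from 4 and comes back at 12, and it replaces catalyst control by a convergent racemic cycloaddition and an enzymatic resolution. Thermal Diels–Alder reaction of 4 with nitroethylene (freshly made from 2-nitroethanol and phthalic anhydride) should give the racemic nitro adducts F1, whose regio- and endo/exo isomers all converge later. Ozonolysis with NaBH(OAc)3 work-up reduces only the new aldehyde and gives the hydroxy ketone F2, and PPh3/I2/imidazole gives the neopentyl iodide F3. Bu3SnH/AIBN in refluxing toluene removes iodine and the nitro group in one radical chain reduction and gives the racemic ketone, that is 12 together with its enantiomer F4. An enantiomer-selective ketoreductase (oxidoreductase class, cofactor recycled with propan-2-ol), chosen by screening, reduces F4 to the alcohol F5 and leaves 12, which is separated by chromatography.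

Step 18 (macrocyclisation). Oligomerisation or retro-aldol cleavage may outcompete closure of the strained trans-bridged ten-membered ring, and the elimination may stall or give the other double-bond geometry. The fallback sets out from 22 and comes back at 28, and it closes the same bond by an irreversible intramolecular Wittig olefination. γ-Bromination of 22 (TMSOTf/Et3N, then NBS, −78 °C) should give the γ-bromobutenolide F6, and PPh3 in MeCN the phosphonium bromide F7. HF·pyridine frees the primary alcohol F8 and Dess–Martin oxidation gives the aldehyde F9. Slow addition of F9 to Et3N in CH2Cl2 at high dilution generates the stabilised ylide, which should close the ring to the macrocycle F10 (free C10 hydroxyl). HF·pyridine as in step 19 then gives 28.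

Step 14 (furan to butenolide). Metalation may occur at the other furan α-position (C6) or the peroxide may over-oxidise the electron-rich furan. The fallback sets out from 19 and comes back at 21, and it uses an oxidative rather than an organometallic route. Dye-sensitised photooxygenation (O2, rose bengal, visible light, iPr2NEt, CH2Cl2/MeOH, −78 °C) adds singlet oxygen across the furan; base-induced fragmentation of the endoperoxide, in which the base removes the less hindered C12–H, should give the γ-hydroxybutenolide F11. NaBH4 reduces its ring-opened aldehyde form and relactonisation gives 21.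

Further compounds

F1 | step 4 | racemic tert-butyl(dimethyl)[(3-methyl-6-nitro-7-oxabicyclo[2.2.1]hept-2-en-1-yl)methoxy]silane, mixture of nitro epimers | CC1=CC2(CO[Si](C)(C)C(C)(C)C)OC1CC2[N+](=O)[O-]
F2 | step 4 | racemic 1-[5-({[tert-butyl(dimethyl)silyl]oxy}methyl)-5-(hydroxymethyl)-4-nitrooxolan-2-yl]ethan-1-one, acetyl and hydroxymethyl cis, one enantiomer drawn | CC(=O)[C@@H]1CC([N+](=O)[O-])[C@@](CO)(CO[Si](C)(C)C(C)(C)C)O1
F3 | step 4 | racemic 1-[5-({[tert-butyl(dimethyl)silyl]oxy}methyl)-5-(iodomethyl)-4-nitrooxolan-2-yl]ethan-1-one, one enantiomer drawn | CC(=O)[C@@H]1CC([N+](=O)[O-])[C@@](CI)(CO[Si](C)(C)C(C)(C)C)O1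
F4 | step 4 | 1-[(2R,5R)-5-({[tert-butyl(dimethyl)silyl]oxy}methyl)-5-methyloxolan-2-yl]ethan-1-one (enantiomer of 12) | CC(=O)[C@H]1CC[C@](C)(CO[Si](C)(C)C(C)(C)C)O1
F5 | step 4 | (1S)-1-[(2R,5R)-5-({[tert-butyl(dimethyl)silyl]oxy}methyl)-5-methyloxolan-2-yl]ethan-1-ol | C[C@H](O)[C@H]1CC[C@](C)(CO[Si](C)(C)C(C)(C)C)O1
F6 | step 18 | 5-bromo derivative of 22 at the butenolide γ-carbon (C6), mixture of epimers | CC(C)[Si](C(C)C)(C(C)C)O[C@H](C1=C(CO[Si](c2ccccc2)(c2ccccc2)C(C)(C)C)C(=O)OC1Br)C[C@@](C)(O)[C@@H]1CC[C@@](C)(CO[Si](C)(C)C(C)(C)C)O1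
F7 | step 18 | triphenylphosphonium bromide from F6 (phosphorus at C6) | CC(C)[Si](C(C)C)(C(C)C)O[C@H](C1=C(CO[Si](c2ccccc2)(c2ccccc2)C(C)(C)C)C(=O)OC1[P+](c3ccccc3)(c3ccccc3)c3ccccc3)C[C@@](C)(O)[C@@H]1CC[C@@](C)(CO[Si](C)(C)C(C)(C)C)O1.[Br-]
F8 | step 18 | C5 primary alcohol of F7 | CC(C)[Si](C(C)C)(C(C)C)O[C@H](C1=C(CO[Si](c2ccccc2)(c2ccccc2)C(C)(C)C)C(=O)OC1[P+](c3ccccc3)(c3ccccc3)c3ccccc3)C[C@@](C)(O)[C@@H]1CC[C@@](C)(CO)O1.[Br-]
F9 | step 18 | C5 aldehyde of F7 | CC(C)[Si](C(C)C)(C(C)C)O[C@H](C1=C(CO[Si](c2ccccc2)(c2ccccc2)C(C)(C)C)C(=O)OC1[P+](c3ccccc3)(c3ccccc3)c3ccccc3)C[C@@](C)(O)[C@@H]1CC[C@@](C)(C=O)O1.[Br-]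
F10 | step 18 | (1S,2E,8S,10R,11S)-6-({[tert-butyl(diphenyl)silyl]oxy}methyl)-10-hydroxy-1,10-dimethyl-8-{[tri(propan-2-yl)silyl]oxy}-4,14-dioxatricyclo[9.2.1.0(3,7)]tetradeca-2,6-dien-5-one | CC(C)[Si](C(C)C)(C(C)C)O[C@H]1C[C@@](C)(O)[C@@H]2CC[C@@](C)(/C=C3/OC(=O)C(CO[Si](c4ccccc4)(c4ccccc4)C(C)(C)C)=C31)O2
F11 | step 14 | 5-hydroxy derivative of 21 at the butenolide γ-carbon (C6), mixture of epimers | CC(C)[Si](C(C)C)(C(C)C)O[C@H](C1=C(CO)C(=O)OC1O)C[C@@](C)(O)[C@@H]1CC[C@@](C)(CO[Si](C)(C)C(C)(C)C)O1
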